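**Strategy.** The synthesis rests on making the benzene ring itself: C4–C3a and C7–C7a are disconnected, giving a 3-prenyl-2-silyloxyfuran and a chiral 4,5-bis(silyloxy) ynoate. A single thermal (4+2) cycloaddition with ring-opening aromatisation should assemble the pentasubstituted arene and place every substituent; it exploits the para-hydroquinone pattern of the carbocycle (oxygen at C4 and C7, prenyl at C6, carbon branches at C3a and C7a). The ynoate precursor carries C3 and C1′ as a syn (4R,5R) diol with orthogonal triethylsilyl and tert-butyldimethylsilyl ethers, made from a glycidate by catalyst-controlled ynone reduction. Sulfur enters afterwards by Mitsunobu inversion at C3, and the tert-butyl ester becomes the thiolactone carbonyl.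

Key step: step 11

Remark: locants C1 to C7a and C1′ are those of the 2-benzothiophen-1(3H)-one skeleton of the target; the syn (4R,5R) ynoate is the diastereomer set by the catalyst in step 8.

**Step 1**
Reactants: 1 furan-2(5H)-one
Product: 3 3-bromofuran-2(5H)-one, via trans-dibromolactone 2 (not isolated)
Conditions: Br2, CH2Cl2, 0 °C to rt; then Et3N, 0 °C
Reagents that add atoms: bromine, BrBr
Why: Bromine adds across the butenolide alkene and triethylamine then removes the acidic α-hydrogen with loss of the β-bromide (bromination–dehydrobromination, E1cB), the standard way to an α-bromobutenolide.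

**Step 2**
Reactants: 3 3-bromofuran-2(5H)-one; 4 tributyl(3-methylbut-2-enyl)stannane
Product: 5 3-(3-methylbut-2-enyl)furan-2(5H)-one
Conditions: Pd2(dba)3 (2.5 mol %), AsPh3 (10 mol %), NMP, 60 °C
Reagents that add atoms: none
Why: Stille cross-coupling of the vinylic bromide with the allylic stannane under ligand-poor palladium catalysis (AsPh3 speeds transmetalation) should deliver the prenyl group through its unsubstituted terminus, and the neutral conditions leave the skipped diene unconjugated.

**Step 3**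
Reactants: 5 3-(3-methylbut-2-enyl)furan-2(5H)-one
Product: 6 tert-butyl(dimethyl){[3-(3-methylbut-2-enyl)furan-2-yl]oxy}silane
Conditions: TBSOTf, Et3N, CH2Cl2, 0 °C
Reagents that add atoms: tert-butyldimethylsilyl trifluoromethanesulfonate, CC(C)(C)[Si](C)(C)OS(=O)(=O)C(F)(F)F
Why: Soft enolisation of the butenolide (silyl triflate on the carbonyl oxygen, amine removes a C5 hydrogen) gives the aromatic 2-silyloxyfuran, the silyl dienol ether formation commonly used for 3-substituted butenolides.

**Step 4**
Reactants: 7 methyl (2R)-oxirane-2-carboxylate; 8 butylmagnesium bromide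
Product: 9 methyl (2R)-2-hydroxyheptanoate
Conditions: CuI (10 mol %), THF, −40 °C; NH4Cl (aq)
Reagents that add atoms: none
Why: Copper-catalysed Grignard opening of the epoxide by SN2 attack at the unsubstituted C3 is faster than addition to the ester at low temperature, and the C2 stereocentre, which is not touched, is carried over from the glycidate.

**Step 5**
Reactants: 9 methyl (2R)-2-hydroxyheptanoate
Product: 10 methyl (2R)-2-(tert-butyldimethylsilyloxy)heptanoate
Conditions: TBSCl, imidazole, DMF, rt
Reagents that add atoms: tert-butyldimethylsilyl chloride, CC(C)(C)[Si](C)(C)Cl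
Why: Imidazole-promoted O-silylation of a secondary alcohol, not basic enough to disturb the α-stereocentre.

**Step 6**
Reactants: 10 methyl (2R)-2-(tert-butyldimethylsilyloxy)heptanoate
Product: 11 (2R)-2-(tert-butyldimethylsilyloxy)-N-methoxy-N-methylheptanamide
Conditions: MeNH(OMe)·HCl, i-PrMgCl, THF, −20 to 0 °C
Reagents that add atoms: N,O-dimethylhydroxylamine hydrochloride, CNOC.Cl
Why: Aminolysis of the methyl ester by the magnesium amide of N,O-dimethylhydroxylamine (Weinreb amide formation) runs below 0 °C, where the α-silyloxy centre is not enolised.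

**Step 7**
Reactants: 11 (2R)-2-(tert-butyldimethylsilyloxy)-N-methoxy-N-methylheptanamide; 12 ethynyltrimethylsilane
Product: 14 (4R)-4-(tert-butyldimethylsilyloxy)-1-(trimethylsilyl)non-1-yn-3-one, via lithium (trimethylsilyl)acetylide 13 (not isolated)
Conditions: 12, n-BuLi, THF, −78 °C; then 11, −78 to 0 °C; NH4Cl (aq)
Reagents that add atoms: none
Why: Weinreb ketone synthesis: the lithium acetylide adds once and the N-methoxy amide adduct releases the ynone only on work-up, so that neither over-addition nor epimerisation of C4 is expected.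

**Step 8**
Reactants: 14 (4R)-4-(tert-butyldimethylsilyloxy)-1-(trimethylsilyl)non-1-yn-3-one
Product: 15 (3R,4R)-4-(tert-butyldimethylsilyloxy)-1-(trimethylsilyl)non-1-yn-3-ol
Conditions: Ru[(S,S)-TsNCH(Ph)CH(Ph)NH](p-cymene) (2 mol %), i-PrOH, rt
Reagents that add atoms: none
Why: Noyori asymmetric transfer hydrogenation of an α,β-acetylenic ketone, in which the new carbinol centre (C3 of 15, later C3 of the target) is set by the (S,S)-diamine ligand of the catalyst (hydride delivered to the face that gives 3R, the alkyne taking the place of the aryl group of the usual model) and not by the neighbouring silyloxy centre, to give the syn diol derivative.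

**Step 9**
Reactants: 15 (3R,4R)-4-(tert-butyldimethylsilyloxy)-1-(trimethylsilyl)non-1-yn-3-ol
Product: 16 (3R,4R)-4-(tert-butyldimethylsilyloxy)-3-(triethylsilyloxy)-1-(trimethylsilyl)non-1-yne
Conditions: TESCl, imidazole, CH2Cl2, 0 °C to rt
Reagents that add atoms: chlorotriethylsilane, CC[Si](Cl)(CC)CC
Why: Imidazole-promoted silylation; the triethylsilyl ether is chosen because it can later be removed in the presence of the tert-butyldimethylsilyl ethers.

**Step 10**
Reactants: 16 (3R,4R)-4-(tert-butyldimethylsilyloxy)-3-(triethylsilyloxy)-1-(trimethylsilyl)non-1-yne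
Product: 18 tert-butyl (4R,5R)-5-(tert-butyldimethylsilyloxy)-4-(triethylsilyloxy)dec-2-ynoate, via lithium acetylide 17 (not isolated)
Conditions: MeLi·LiBr, THF, 0 °C to rt; then Boc2O, −78 to 0 °C
Reagents that add atoms: di-tert-butyl dicarbonate, CC(C)(C)OC(=O)OC(=O)OC(C)(C)C
Why: Methyllithium cleaves the alkynyl carbon–silicon bond to the lithium acetylide (silicon–lithium exchange), which is acylated by Boc2O; the hindered tert-butyl ynoate does not react with a second acetylide and the propargylic centre is not deprotonated.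

**Step 11**
Reactants: 6 tert-butyl(dimethyl){[3-(3-methylbut-2-enyl)furan-2-yl]oxy}silane; 18 tert-butyl (4R,5R)-5-(tert-butyldimethylsilyloxy)-4-(triethylsilyloxy)dec-2-ynoate
Product: 20 tert-butyl 2-[(1R,2R)-2-(tert-butyldimethylsilyloxy)-1-(triethylsilyloxy)heptyl]-6-(tert-butyldimethylsilyloxy)-3-hydroxy-5-(3-methylbut-2-enyl)benzoate, via oxa-bridged cycloadduct 19 (not isolated)
Conditions: 6 (1.5 equiv), PhMe (1 M), 110 °C, sealed tube
Reagents that add atoms: none
Why: The silyloxyfuran 6 behaves as a cyclic silyl ketene acetal and should serve as the 4π partner for the acetylenic ester 18 in an asynchronous (4+2) cycloaddition (the furan C5–ynoate β-carbon bond, C4–C3a, leading and the bond to the ester-bearing carbon, C7–C7a, following); the oxygen bridge of 19 then ionises at the silyloxy-bearing bridgehead and loss of the proton at the other bridgehead aromatises the ring, so that the former furan oxygen becomes the C4 hydroxyl and the silyl ether stays on C7. The nearest precedent class is the cycloaddition of 2-oxygenated furans (alkoxy or silyloxy) with alkynoates, whose oxa-bridged adducts open spontaneously to para-oxygenated phenols. The one ring formed, the benzene ring, is closed by intermolecular cycloaddition, both of its new bonds arising in the same event. No stereocentre is created (the bridgeheads of 19 vanish on aromatisation), and the two carbinol centres are carried through because neither is labile under neutral thermal conditions. The step needs regioselectivity, which the partners secure electronically: the nucleophilic terminus of the diene is the unsubstituted furan C5 and the electrophilic terminus of the dienophile is the ynoate β-carbon bearing the chiral chain, so the ester lands on C7a next to the C7 silyl ether and the prenyl group on C6. It also needs chemoselectivity for the ynoate over the prenyl alkene, which is unactivated and inert at this temperature, and the excess of 6 offsets its thermal lability.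

**Step 12**
Reactants: 20 tert-butyl 2-[(1R,2R)-2-(tert-butyldimethylsilyloxy)-1-(triethylsilyloxy)heptyl]-6-(tert-butyldimethylsilyloxy)-3-hydroxy-5-(3-methylbut-2-enyl)benzoate
Product: 21 tert-butyl 3,6-bis(tert-butyldimethylsilyloxy)-2-[(1R,2R)-2-(tert-butyldimethylsilyloxy)-1-(triethylsilyloxy)heptyl]-5-(3-methylbut-2-enyl)benzoate
Conditions: TBSCl, imidazole, DMF, rt
Reagents that add atoms: tert-butyldimethylsilyl chloride, CC(C)(C)[Si](C)(C)Cl
Why: Imidazole-promoted silylation of the phenol, needed so that the C4 oxygen cannot trigger ortho-quinone methide formation when C3 is activated later.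

**Step 13**
Reactants: 21 tert-butyl 3,6-bis(tert-butyldimethylsilyloxy)-2-[(1R,2R)-2-(tert-butyldimethylsilyloxy)-1-(triethylsilyloxy)heptyl]-5-(3-methylbut-2-enyl)benzoate
Product: 22 tert-butyl 3,6-bis(tert-butyldimethylsilyloxy)-2-[(1R,2R)-2-(tert-butyldimethylsilyloxy)-1-hydroxyheptyl]-5-(3-methylbut-2-enyl)benzoate
Conditions: PPTS, MeOH/CH2Cl2, 0 °C to rt
Reagents that add atoms: none
Why: Acid-catalysed methanolysis removes the secondary triethylsilyl ether far faster than the bulkier alkyl and the aryl tert-butyldimethylsilyl ethers, and the hindered tert-butyl ester does not lactonise onto the freed alcohol.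

**Step 14**
Reactants: 22 tert-butyl 3,6-bis(tert-butyldimethylsilyloxy)-2-[(1R,2R)-2-(tert-butyldimethylsilyloxy)-1-hydroxyheptyl]-5-(3-methylbut-2-enyl)benzoate
Product: 23 tert-butyl 2-[(1S,2R)-1-(acetylsulfanyl)-2-(tert-butyldimethylsilyloxy)heptyl]-3,6-bis(tert-butyldimethylsilyloxy)-5-(3-methylbut-2-enyl)benzoate
Conditions: PPh3, DIAD, THF, 0 °C; then AcSH and 22, 0 °C to rt
Reagents that add atoms: thioacetic acid, CC(=O)S
Why: Mitsunobu thioesterification: thioacetic acid is acidic enough to protonate the betaine, and thioacetate then displaces the phosphonium-activated benzylic oxygen by SN2, so that the C3 stereocentre is set by inversion of the 1R carbinol to the 1S thioester.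

**Step 15**
Reactants: 23 tert-butyl 2-[(1S,2R)-1-(acetylsulfanyl)-2-(tert-butyldimethylsilyloxy)heptyl]-3,6-bis(tert-butyldimethylsilyloxy)-5-(3-methylbut-2-enyl)benzoate
Product: 24 2-[(1S,2R)-1-(acetylsulfanyl)-2-(tert-butyldimethylsilyloxy)heptyl]-3,6-bis(tert-butyldimethylsilyloxy)-5-(3-methylbut-2-enyl)benzoic acid
Conditions: TFA/CH2Cl2 (1:4), 0 °C
Reagents that add atoms: none
Why: Acidolysis of the tert-butyl ester by alkyl–oxygen cleavage with loss of isobutene; the thioacetate is stable to acid, sulfur stays protected against tert-butylation, and at 0 °C with short contact the silyl ethers and the prenyl alkene should survive.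

**Step 16**
Reactants: 24 2-[(1S,2R)-1-(acetylsulfanyl)-2-(tert-butyldimethylsilyloxy)heptyl]-3,6-bis(tert-butyldimethylsilyloxy)-5-(3-methylbut-2-enyl)benzoic acid
Product: 26 (3S)-4,7-bis(tert-butyldimethylsilyloxy)-3-[(1R)-1-(tert-butyldimethylsilyloxy)hexyl]-6-(3-methylbut-2-enyl)-2-benzothiophen-1(3H)-one, via mercapto acid 25 (not isolated)
Conditions: pyrrolidine, CH2Cl2 (degassed), 0 °C; 1 M HCl wash; then EDC·HCl, DMAP (cat.), CH2Cl2, 0 °C to rt
Reagents that add atoms: none
Why: Aminolysis of the thioacetate frees the thiol, and carbodiimide activation of the neighbouring carboxylic acid then closes the five-membered thiolactone (Steglich-type thioesterification, 5-exo-trig) without touching C3.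

**Step 17**
Reactants: 26 (3S)-4,7-bis(tert-butyldimethylsilyloxy)-3-[(1R)-1-(tert-butyldimethylsilyloxy)hexyl]-6-(3-methylbut-2-enyl)-2-benzothiophen-1(3H)-one
Product: 27 asperglaucin A, (3S)-4,7-dihydroxy-3-[(1R)-1-hydroxyhexyl]-6-(3-methylbut-2-enyl)-2-benzothiophen-1(3H)-one
Conditions: HF·pyridine, pyridine, THF, 0 °C to rt
Reagents that add atoms: none
Why: Fluoride-driven cleavage of the three silyl ethers under buffered, non-basic conditions, chosen so that the thiolactone is neither opened nor transacylated onto the freed C1′ hydroxyl.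

**Compound list**

1 | furan-2(5H)-one | O=C1OCC=C1 | starting material
2 | trans-3,4-dibromodihydrofuran-2(3H)-one (racemic) | O=C1OCC(Br)C1Br | intermediate (not isolated)
3 | 3-bromofuran-2(5H)-one | O=C1OCC=C1Br | intermediate
4 | tributyl(3-methylbut-2-enyl)stannane | CCCC[Sn](CCCC)(CCCC)CC=C(C)C | starting material
5 | 3-(3-methylbut-2-enyl)furan-2(5H)-one | CC(C)=CCC1=CCOC1=O | intermediate
6 | tert-butyl(dimethyl){[3-(3-methylbut-2-enyl)furan-2-yl]oxy}silane | CC(C)=CCc1ccoc1O[Si](C)(C)C(C)(C)C | intermediate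
7 | methyl (2R)-oxirane-2-carboxylate | COC(=O)[C@H]1CO1 | starting material
8 | butylmagnesium bromide | CCCC[Mg]Br | starting material
9 | methyl (2R)-2-hydroxyheptanoate | CCCCC[C@@H](O)C(=O)OC | intermediate
10 | methyl (2R)-2-(tert-butyldimethylsilyloxy)heptanoate | CCCCC[C@@H](O[Si](C)(C)C(C)(C)C)C(=O)OC | intermediate
11 | (2R)-2-(tert-butyldimethylsilyloxy)-N-methoxy-N-methylheptanamide | CCCCC[C@@H](O[Si](C)(C)C(C)(C)C)C(=O)N(C)OC | intermediate
12 | ethynyltrimethylsilane | C#C[Si](C)(C)C | starting material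
13 | lithium (trimethylsilyl)acetylide | [Li]C#C[Si](C)(C)C | intermediate (not isolated)
14 | (4R)-4-(tert-butyldimethylsilyloxy)-1-(trimethylsilyl)non-1-yn-3-one | CCCCC[C@@H](O[Si](C)(C)C(C)(C)C)C(=O)C#C[Si](C)(C)C | intermediate
15 | (3R,4R)-4-(tert-butyldimethylsilyloxy)-1-(trimethylsilyl)non-1-yn-3-ol | CCCCC[C@@H](O[Si](C)(C)C(C)(C)C)[C@H](O)C#C[Si](C)(C)C | intermediate
16 | (3R,4R)-4-(tert-butyldimethylsilyloxy)-3-(triethylsilyloxy)-1-(trimethylsilyl)non-1-yne | CCCCC[C@@H](O[Si](C)(C)C(C)(C)C)[C@H](O[Si](CC)(CC)CC)C#C[Si](C)(C)C | intermediate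
17 | lithium (3R,4R)-4-(tert-butyldimethylsilyloxy)-3-(triethylsilyloxy)non-1-yn-1-ide | CCCCC[C@@H](O[Si](C)(C)C(C)(C)C)[C@H](O[Si](CC)(CC)CC)C#C[Li] | intermediate (not isolated)
18 | tert-butyl (4R,5R)-5-(tert-butyldimethylsilyloxy)-4-(triethylsilyloxy)dec-2-ynoate | CCCCC[C@@H](O[Si](C)(C)C(C)(C)C)[C@H](O[Si](CC)(CC)CC)C#CC(=O)OC(C)(C)C | intermediate (key-step precursor)
19 | tert-butyl 1-(tert-butyldimethylsilyloxy)-3-[(1R,2R)-2-(tert-butyldimethylsilyloxy)-1-(triethylsilyloxy)heptyl]-6-(3-methylbut-2-enyl)-7-oxabicyclo[2.2.1]hepta-2,5-diene-2-carboxylate (bridgehead epimers) | CCCCC[C@@H](O[Si](C)(C)C(C)(C)C)[C@H](O[Si](CC)(CC)CC)C1=C(C(=O)OC(C)(C)C)C2(O[Si](C)(C)C(C)(C)C)OC1C=C2CC=C(C)C | intermediate (not isolated)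
20 | tert-butyl 2-[(1R,2R)-2-(tert-butyldimethylsilyloxy)-1-(triethylsilyloxy)heptyl]-6-(tert-butyldimethylsilyloxy)-3-hydroxy-5-(3-methylbut-2-enyl)benzoate | CCCCC[C@@H](O[Si](C)(C)C(C)(C)C)[C@H](O[Si](CC)(CC)CC)c1c(O)cc(CC=C(C)C)c(O[Si](C)(C)C(C)(C)C)c1C(=O)OC(C)(C)C | intermediate (key-step product)
21 | tert-butyl 3,6-bis(tert-butyldimethylsilyloxy)-2-[(1R,2R)-2-(tert-butyldimethylsilyloxy)-1-(triethylsilyloxy)heptyl]-5-(3-methylbut-2-enyl)benzoate | CCCCC[C@@H](O[Si](C)(C)C(C)(C)C)[C@H](O[Si](CC)(CC)CC)c1c(O[Si](C)(C)C(C)(C)C)cc(CC=C(C)C)c(O[Si](C)(C)C(C)(C)C)c1C(=O)OC(C)(C)C | intermediate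
22 | tert-butyl 3,6-bis(tert-butyldimethylsilyloxy)-2-[(1R,2R)-2-(tert-butyldimethylsilyloxy)-1-hydroxyheptyl]-5-(3-methylbut-2-enyl)benzoate | CCCCC[C@@H](O[Si](C)(C)C(C)(C)C)[C@H](O)c1c(O[Si](C)(C)C(C)(C)C)cc(CC=C(C)C)c(O[Si](C)(C)C(C)(C)C)c1C(=O)OC(C)(C)C | intermediate
23 | tert-butyl 2-[(1S,2R)-1-(acetylsulfanyl)-2-(tert-butyldimethylsilyloxy)heptyl]-3,6-bis(tert-butyldimethylsilyloxy)-5-(3-methylbut-2-enyl)benzoate | CCCCC[C@@H](O[Si](C)(C)C(C)(C)C)[C@@H](SC(C)=O)c1c(O[Si](C)(C)C(C)(C)C)cc(CC=C(C)C)c(O[Si](C)(C)C(C)(C)C)c1C(=O)OC(C)(C)C | intermediate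
24 | 2-[(1S,2R)-1-(acetylsulfanyl)-2-(tert-butyldimethylsilyloxy)heptyl]-3,6-bis(tert-butyldimethylsilyloxy)-5-(3-methylbut-2-enyl)benzoic acid | CCCCC[C@@H](O[Si](C)(C)C(C)(C)C)[C@@H](SC(C)=O)c1c(O[Si](C)(C)C(C)(C)C)cc(CC=C(C)C)c(O[Si](C)(C)C(C)(C)C)c1C(=O)O | intermediate
25 | 3,6-bis(tert-butyldimethylsilyloxy)-2-[(1S,2R)-2-(tert-butyldimethylsilyloxy)-1-sulfanylheptyl]-5-(3-methylbut-2-enyl)benzoic acid | CCCCC[C@@H](O[Si](C)(C)C(C)(C)C)[C@@H](S)c1c(O[Si](C)(C)C(C)(C)C)cc(CC=C(C)C)c(O[Si](C)(C)C(C)(C)C)c1C(=O)O | intermediate (not isolated)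
26 | (3S)-4,7-bis(tert-butyldimethylsilyloxy)-3-[(1R)-1-(tert-butyldimethylsilyloxy)hexyl]-6-(3-methylbut-2-enyl)-2-benzothiophen-1(3H)-one | CCCCC[C@@H](O[Si](C)(C)C(C)(C)C)[C@H]1SC(=O)c2c(O[Si](C)(C)C(C)(C)C)c(CC=C(C)C)cc(O[Si](C)(C)C(C)(C)C)c21 | intermediate
27 | asperglaucin A, (3S)-4,7-dihydroxy-3-[(1R)-1-hydroxyhexyl]-6-(3-methylbut-2-enyl)-2-benzothiophen-1(3H)-one | CCCCC[C@@H](O)[C@H]1SC(=O)c2c(O)c(CC=C(C)C)cc(O)c21 | target

**Step count.** Total: 17 steps (3 to the silyloxyfuran, 7 to the ynoate, the key step, 6 after it). Longest linear sequence: 14 steps (steps 4 to 17).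

**Steps most likely to fail**

Step 11. The trisubstituted, β-branched ynoate may cycloadd so slowly that the silyloxyfuran is lost to desilylation or self-condensation, or the bridged adduct may collapse with silyl transfer instead of clean aromatisation. The fallback uses a more electrophilic dienophile and restores the ester oxidation level afterwards. Setting out from 16, the acetylide 17 would be formylated with DMF to the ynal (4R,5R)-5-(tert-butyldimethylsilyloxy)-4-(triethylsilyloxy)dec-2-ynal F1. Its thermal cycloaddition with 6 (PhMe, 60 °C) and aromatisation should give, with the same orientation, 2-[(1R,2R)-2-(tert-butyldimethylsilyloxy)-1-(triethylsilyloxy)heptyl]-6-(tert-butyldimethylsilyloxy)-3-hydroxy-5-(3-methylbut-2-enyl)benzaldehyde F2. Silylation (TBSCl, imidazole) would give the bis(silyl ether) aldehyde 3,6-bis(tert-butyldimethylsilyloxy)-2-[(1R,2R)-2-(tert-butyldimethylsilyloxy)-1-(triethylsilyloxy)heptyl]-5-(3-methylbut-2-enyl)benzaldehyde F3. Pinnick oxidation (NaClO2, NaH2PO4, 2-methylbut-2-ene) would give the corresponding benzoic acid F4. O-Alkylation of this hindered acid with N,N-dimethylformamide di-tert-butyl acetal (PhMe, 80 °C) would come back to the route at 21.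

Step 14. Displacement at the doubly ortho-substituted, β-branched benzylic carbinol may be slow, so that the activated oxygen is captured by the neighbouring ester carbonyl (lactone formation with loss of isobutene) or ionises with erosion of the inversion. The fallback separates activation from displacement and avoids phosphonium species. From 22, the methanesulfonate tert-butyl 3,6-bis(tert-butyldimethylsilyloxy)-2-[(1R,2R)-2-(tert-butyldimethylsilyloxy)-1-(methylsulfonyloxy)heptyl]-5-(3-methylbut-2-enyl)benzoate F5 would be formed through the sulfene pathway (MsCl, Et3N, CH2Cl2, −20 °C), which tolerates hindered alcohols. It would be displaced at low temperature with caesium thioacetate (CsSAc, DMF), a poorly solvated and therefore faster sulfur nucleophile, to come back at 23.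

Step 15. The strong acid may protonate the prenyl alkene, leading to cyclisation onto the C7 oxygen, or strip the C1′ silyl ether before the ester is cleaved. The fallback uses no Brønsted acid and transfers the acyl group directly from the ester. From 23, aminolysis (pyrrolidine, CH2Cl2) would give the thiol ester tert-butyl 3,6-bis(tert-butyldimethylsilyloxy)-2-[(1S,2R)-2-(tert-butyldimethylsilyloxy)-1-sulfanylheptyl]-5-(3-methylbut-2-enyl)benzoate F6. Its dimethylaluminium thiolate (AlMe3, PhMe, 0 to 60 °C) should attack the ester intramolecularly with expulsion of aluminium tert-butoxide, the known ester-to-thioester conversion with aluminium thiolates, to come back at 26.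

**Further compounds**

F1 | step 11 | (4R,5R)-5-(tert-butyldimethylsilyloxy)-4-(triethylsilyloxy)dec-2-ynal | CCCCC[C@@H](O[Si](C)(C)C(C)(C)C)[C@H](O[Si](CC)(CC)CC)C#CC=O
F2 | step 11 | 2-[(1R,2R)-2-(tert-butyldimethylsilyloxy)-1-(triethylsilyloxy)heptyl]-6-(tert-butyldimethylsilyloxy)-3-hydroxy-5-(3-methylbut-2-enyl)benzaldehyde | CCCCC[C@@H](O[Si](C)(C)C(C)(C)C)[C@H](O[Si](CC)(CC)CC)c1c(O)cc(CC=C(C)C)c(O[Si](C)(C)C(C)(C)C)c1C=O
F3 | step 11 | 3,6-bis(tert-butyldimethylsilyloxy)-2-[(1R,2R)-2-(tert-butyldimethylsilyloxy)-1-(triethylsilyloxy)heptyl]-5-(3-methylbut-2-enyl)benzaldehyde | CCCCC[C@@H](O[Si](C)(C)C(C)(C)C)[C@H](O[Si](CC)(CC)CC)c1c(O[Si](C)(C)C(C)(C)C)cc(CC=C(C)C)c(O[Si](C)(C)C(C)(C)C)c1C=O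
F4 | step 11 | 3,6-bis(tert-butyldimethylsilyloxy)-2-[(1R,2R)-2-(tert-butyldimethylsilyloxy)-1-(triethylsilyloxy)heptyl]-5-(3-methylbut-2-enyl)benzoic acid | CCCCC[C@@H](O[Si](C)(C)C(C)(C)C)[C@H](O[Si](CC)(CC)CC)c1c(O[Si](C)(C)C(C)(C)C)cc(CC=C(C)C)c(O[Si](C)(C)C(C)(C)C)c1C(=O)O
F5 | step 14 | tert-butyl 3,6-bis(tert-butyldimethylsilyloxy)-2-[(1R,2R)-2-(tert-butyldimethylsilyloxy)-1-(methylsulfonyloxy)heptyl]-5-(3-methylbut-2-enyl)benzoate | CCCCC[C@@H](O[Si](C)(C)C(C)(C)C)[C@H](OS(C)(=O)=O)c1c(O[Si](C)(C)C(C)(C)C)cc(CC=C(C)C)c(O[Si](C)(C)C(C)(C)C)c1C(=O)OC(C)(C)C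
F6 | step 15 | tert-butyl 3,6-bis(tert-butyldimethylsilyloxy)-2-[(1S,2R)-2-(tert-butyldimethylsilyloxy)-1-sulfanylheptyl]-5-(3-methylbut-2-enyl)benzoate | CCCCC[C@@H](O[Si](C)(C)C(C)(C)C)[C@@H](S)c1c(O[Si](C)(C)C(C)(C)C)cc(CC=C(C)C)c(O[Si](C)(C)C(C)(C)C)c1C(=O)OC(C)(C)C
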